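**Strategy.** Everything rests on cutting ring C of the upper epicatechin unit at C2–C3 and C4–C4a. The lower 4β→6 dimer is built first and given an (E)-2-acetoxyvinyl group on C8 of its middle unit, the future C4 and C3. An O-aryl oxocarbenium ion assembled from 3,5-dibenzyloxyphenol and 3,4-dibenzyloxybenzaldehyde (ring A, O1, C2, ring B) then engages this alkene in a chiral-acid-controlled oxa-Povarov [4+2] annulation. The step exploits the aryl ether array C4a=C8a–O1 of ring A as a cationic heterodiene, closes ring C and sets C2, C3 and C4 at once. Deacetylation and hydrogenolysis finish.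

Key step: step 10

Assumption: whichever enantiomer of the N-triflylphosphoramide leads to the (2R) upper unit is taken as the catalyst. 3,5-Dibenzyloxyphenol, 3,4-dibenzyloxybenzaldehyde and vinylboronic acid pinacol ester are taken as commercial.

**Step 1**
Reactants: 1 (−)-epicatechin
Product: 2 5,7,3',4'-tetra-O-benzyl-(−)-epicatechin
Conditions: BnBr (4.2 equiv), K2CO3, DMF, 0 °C → rt
Reagents that add atoms: benzyl bromide, BrCc1ccccc1
Why: Williamson etherification; the carbonate deprotonates only the four phenols, so the secondary 3-OH stays free and no stereocentre is touched.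

**Step 2**
Reactants: 2 5,7,3',4'-tetra-O-benzyl-(−)-epicatechin
Product: 3 8-bromo-5,7,3',4'-tetra-O-benzyl-(−)-epicatechin
Conditions: NBS (1.05 equiv), CH2Cl2, −78 °C → rt
Reagents that add atoms: N-bromosuccinimide, O=C1CCC(=O)N1Br
Why: electrophilic aromatic bromination; C8 is the most nucleophilic position of ring A in benzylated flavan-3-ols, and the bromine later blocks C8 so that this unit can only react at C6.

**Step 3**
Reactants: 2 5,7,3',4'-tetra-O-benzyl-(−)-epicatechin
Product: 5 4β-(2-ethoxyethoxy)-5,7,3',4'-tetra-O-benzylepicatechin, via flavan-4-yl cation 4 (not isolated)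
Conditions: DDQ (2 equiv), 2-ethoxyethanol (5 equiv), CH2Cl2, rt; then DMAP
Reagents that add atoms: 2-ethoxyethanol, CCOCCO
Why: DDQ oxidative C–H etherification; hydride abstraction at the ring-A-activated C4 gives cation 4, which the alcohol should capture on the face trans to the 3-OH (4β).

**Step 4**
Reactants: 5 4β-(2-ethoxyethoxy)-5,7,3',4'-tetra-O-benzylepicatechin
Product: 6 8-iodo-4β-(2-ethoxyethoxy)-5,7,3',4'-tetra-O-benzylepicatechin
Conditions: NIS (1.1 equiv), NaHCO3, CH2Cl2, −40 → 0 °C
Reagents that add atoms: N-iodosuccinimide, O=C1CCC(=O)N1I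
Why: electrophilic aromatic iodination at C8, by analogy with the bromination of step 2; the buffered neutral medium spares the acid-labile 4-alkoxy group, and the iodine both blocks self-condensation and is the later cross-coupling handle.

**Step 5**
Reactants: 6 8-iodo-4β-(2-ethoxyethoxy)-5,7,3',4'-tetra-O-benzylepicatechin; 3 8-bromo-5,7,3',4'-tetra-O-benzyl-(−)-epicatechin (3 equiv)
Product: 8 8-iodo-epicatechin-(4β→6)-8-bromo-epicatechin octabenzyl ether (3-OH free in both units), via 8-iodoflavan-4-yl cation 7 (not isolated)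
Conditions: TMSOTf (0.3 equiv), CH2Cl2, −78 °C; Et3N quench
Reagents that add atoms: none
Why: Lewis-acid-mediated Friedel–Crafts alkylation; ionisation of the 4-alkoxy group gives cation 7, which the bromine-blocked nucleophile can attack only through C6, and attack trans to the 3-OH should set C4 of the middle unit as 4β.

**Step 6**
Reactants: 8 8-iodo-epicatechin-(4β→6)-8-bromo-epicatechin octabenzyl ether
Product: 9 3,3'-di-O-acetate of dimer 8
Conditions: Ac2O, pyridine, DMAP (cat.), CH2Cl2, rt
Reagents that add atoms: acetic anhydride, CC(=O)OC(C)=O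
Why: DMAP-catalysed acylation; the two secondary alcohols are masked because free hydroxyls would intercept the oxocarbenium ion of step 10.

**Step 7**
Reactants: 9 dimer diacetate (aryl iodide on the middle unit, aryl bromide on the lower unit); 10 vinylboronic acid pinacol ester (3 equiv)
Product: 11 dimer diacetate carrying an (E)-2-(pinacolboryl)vinyl group on C8 of the middle unit
Conditions: Pd(OAc)2 (10 mol%), P(o-tol)3 (20 mol%), Et3N, toluene, 90 °C, anhydrous
Reagents that add atoms: none
Why: Heck–Mizoroki reaction with retention of boron; zerovalent palladium inserts into the C–I bond far faster than into the electron-rich C–Br bond, the amine base without water suppresses Suzuki-type transmetalation, and syn-insertion then β-hydride elimination should give the (E)-alkene.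

**Step 8**
Reactants: 11 (E)-styrylboronate dimer diacetate
Product: 12 dimer diacetate carrying an (E)-2-acetoxyvinyl group on C8 of the middle unit
Conditions: Cu(OAc)2 (2.5 equiv), pyridine, 4 Å MS, DMF, 50 °C
Reagents that add atoms: copper diacetate, CC(=O)[O-].CC(=O)[O-].[Cu+2]
Why: Chan–Lam–Evans C–O coupling; the alkenyl group is transferred from boron to divalent copper acetate and C–O reductive elimination from trivalent copper should proceed with retention of the (E) geometry.

**Step 9**
Reactants: 13 3,4-bis(benzyloxy)benzaldehyde; 14 3,5-bis(benzyloxy)phenol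
Product: 16 [3,5-bis(benzyloxy)phenoxy][3,4-bis(benzyloxy)phenyl]methyl pivalate (racemic), via α-chlorobenzyl pivalate 15 (not isolated)
Conditions: PivCl (1.0 equiv), ZnCl2 (2 mol%), CH2Cl2, 0 °C → rt; then added to 14, Cs2CO3, DMF, −20 → 0 °C; filtration through basic alumina
Reagents that add atoms: pivaloyl chloride, CC(C)(C)C(Cl)=O
Why: ZnCl2-catalysed addition of the acyl chloride across the aldehyde C=O gives 15, whose readily ionised chloride is displaced by the caesium phenoxide on oxygen (as in acyloxymethyl ether formation), the hindered pivalate resisting acyl transfer.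

**Step 10**
Reactants: 12 (E)-enol acetate dimer diacetate; 16 O-aryl O-pivaloyl acetal (1.5 equiv, added slowly)
Product: 18 epicatechin-(4β→8)-epicatechin-(4β→6)-8-bromo-epicatechin dodecabenzyl ether 3,3',3''-triacetate, via O-aryl oxocarbenium ion 17 (not isolated)
Conditions: 3,3'-bis(2,4,6-triisopropylphenyl)-1,1'-binaphthyl-2,2'-diyl N-triflylphosphoramide (10 mol%, the enantiomer that furnishes the (2R) upper unit), 5 Å MS, toluene/CH2Cl2, −60 → −30 °C
Reagents that add atoms: none
Why: Proposed new method: the chiral acid protonates the pivalate of 16 and expels pivalic acid to give the (E)-oxocarbenium ion 17 as a contact ion pair, which reacts as a cationic 2-oxadiene (C4a=C8a–O1=C2) with the enol acetate of 12 in an asynchronous [4+2] annulation: the acetoxy-bearing carbon bonds to C2 first, the ortho carbon of the phloroglucinol ring captures the emerging trioxybenzylic cation at C4, and loss of the arene proton regenerates the acid. The closest known reaction types are the racemic Lewis-acid oxa-Povarov reaction of O-aryl oxocarbenium ions with styrenes and the chiral-Brønsted-acid-catalysed Povarov reaction of N-aryl iminium ions; a face-controlled oxa variant with an enol ester has not been shown. One ring is closed, ring C of the upper unit, in the [4+2] mode, its second bond being a 6-exo-trig Friedel–Crafts attack on the benzylic cation. C2 is set by the chiral counter-anion, which shields one face of 17; C3 should follow from C2 through an endo placement of the acetoxy group (carbonyl-to-cation attraction, the bulky di-ortho-substituted aryl group exo, no peri strain with the 5-benzyloxy group), giving 2,3-cis; C4 should follow from C3 because the (E) geometry is transferred suprafacially and, if the cation relaxes, acetoxy participation and allylic 1,3-strain both direct closure anti to the C3 oxygen, giving 3,4-trans. Regioselectivity requires the alkene to react as a styrene and not as an enol, which the weakly donating acetoxy group set against the strongly donating trioxyaryl group secures. Chemoselectivity requires the cation to prefer the alkene over arene C–H positions, which the bromine on C8 of the lower unit, the flanked C6 of the middle unit, the acetate masking of the alcohols and slow addition of 16 are meant to secure.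

**Step 11**
Reactants: 18 protected trimer triacetate
Product: 19 epicatechin-(4β→8)-epicatechin-(4β→6)-8-bromo-epicatechin dodecabenzyl ether (three 3-OH free)
Conditions: NaOMe (cat.), MeOH/THF, rt → 40 °C
Reagents that add atoms: none
Why: Zemplén transesterification removes the three acetates as methyl acetate; benzyl ethers and the aryl bromide are inert, and benzylated flavans should not epimerise under these conditions.

**Step 12**
Reactants: 19 trimer triol dodecabenzyl ether bromide
Product: 20 epicatechin-(4β→8)-epicatechin-(4β→6)-epicatechin (CNP0178679.3)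
Conditions: H2 (1 atm), Pd(OH)2/C, Et3N (1.1 equiv), THF/MeOH/H2O, rt
Reagents that add atoms: none
Why: catalytic hydrogenolysis cleaves the twelve benzyl ethers and the aryl C–Br bond (the amine takes up HBr) without touching the nine stereocentres.

**Compound list**
1 | (−)-epicatechin | Oc1cc(O)c2c(c1)O[C@H](c1ccc(O)c(O)c1)[C@H](O)C2 | starting material
2 | 5,7,3',4'-tetra-O-benzyl-(−)-epicatechin | c1ccccc1COc1cc(OCc3ccccc3)c2c(c1)O[C@H](c1ccc(OCc3ccccc3)c(OCc3ccccc3)c1)[C@H](O)C2 | intermediate
3 | 8-bromo-5,7,3',4'-tetra-O-benzyl-(−)-epicatechin | c1ccccc1COc1cc(OCc3ccccc3)c2c(c1Br)O[C@H](c1ccc(OCc3ccccc3)c(OCc3ccccc3)c1)[C@H](O)C2 | intermediate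
4 | tetra-O-benzyl-epicatechin flavan-4-yl cation | c1ccccc1COc1cc(OCc3ccccc3)c2c(c1)O[C@H](c1ccc(OCc3ccccc3)c(OCc3ccccc3)c1)[C@H](O)[CH+]2 | intermediate (not isolated)
5 | 4β-(2-ethoxyethoxy)-5,7,3',4'-tetra-O-benzylepicatechin | c1ccccc1COc1cc(OCc3ccccc3)c2c(c1)O[C@H](c1ccc(OCc3ccccc3)c(OCc3ccccc3)c1)[C@H](O)[C@H]2OCCOCC | intermediate
6 | 8-iodo-4β-(2-ethoxyethoxy)-5,7,3',4'-tetra-O-benzylepicatechin | c1ccccc1COc1cc(OCc3ccccc3)c2c(c1I)O[C@H](c1ccc(OCc3ccccc3)c(OCc3ccccc3)c1)[C@H](O)[C@H]2OCCOCC | intermediate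
7 | 8-iodo-tetra-O-benzyl-epicatechin flavan-4-yl cation | c1ccccc1COc1cc(OCc3ccccc3)c2c(c1I)O[C@H](c1ccc(OCc3ccccc3)c(OCc3ccccc3)c1)[C@H](O)[CH+]2 | intermediate (not isolated)
8 | 8-iodo-epicatechin-(4β→6)-8-bromo-epicatechin octabenzyl ether | Ic1c(OCc3ccccc3)cc(OCc3ccccc3)c2c1O[C@H](c1ccc(OCc3ccccc3)c(OCc3ccccc3)c1)[C@H](O)[C@H]2c1c(OCc3ccccc3)c(Br)c2c(c1OCc3ccccc3)C[C@@H](O)[C@@H](c1ccc(OCc3ccccc3)c(OCc3ccccc3)c1)O2 | intermediate
9 | di-O-acetate of 8 | Ic1c(OCc3ccccc3)cc(OCc3ccccc3)c2c1O[C@H](c1ccc(OCc3ccccc3)c(OCc3ccccc3)c1)[C@H](OC(C)=O)[C@H]2c1c(OCc3ccccc3)c(Br)c2c(c1OCc3ccccc3)C[C@@H](OC(C)=O)[C@@H](c1ccc(OCc3ccccc3)c(OCc3ccccc3)c1)O2 | intermediate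
10 | vinylboronic acid pinacol ester | C=CB1OC(C)(C)C(C)(C)O1 | starting material
11 | dimer diacetate with (E)-2-(pinacolboryl)vinyl on C8 of the middle unit | B1(OC(C)(C)C(C)(C)O1)/C=C/c1c(OCc3ccccc3)cc(OCc3ccccc3)c2c1O[C@H](c1ccc(OCc3ccccc3)c(OCc3ccccc3)c1)[C@H](OC(C)=O)[C@H]2c1c(OCc3ccccc3)c(Br)c2c(c1OCc3ccccc3)C[C@@H](OC(C)=O)[C@@H](c1ccc(OCc3ccccc3)c(OCc3ccccc3)c1)O2 | intermediate
12 | dimer diacetate with (E)-2-acetoxyvinyl on C8 of the middle unit | CC(=O)O/C=C/c1c(OCc3ccccc3)cc(OCc3ccccc3)c2c1O[C@H](c1ccc(OCc3ccccc3)c(OCc3ccccc3)c1)[C@H](OC(C)=O)[C@H]2c1c(OCc3ccccc3)c(Br)c2c(c1OCc3ccccc3)C[C@@H](OC(C)=O)[C@@H](c1ccc(OCc3ccccc3)c(OCc3ccccc3)c1)O2 | intermediate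
13 | 3,4-bis(benzyloxy)benzaldehyde | O=Cc1ccc(OCc2ccccc2)c(OCc2ccccc2)c1 | starting material
14 | 3,5-bis(benzyloxy)phenol | Oc1cc(OCc2ccccc2)cc(OCc2ccccc2)c1 | starting material
15 | chloro[3,4-bis(benzyloxy)phenyl]methyl pivalate (racemic) | CC(C)(C)C(=O)OC(Cl)c1ccc(OCc2ccccc2)c(OCc2ccccc2)c1 | intermediate (not isolated)
16 | [3,5-bis(benzyloxy)phenoxy][3,4-bis(benzyloxy)phenyl]methyl pivalate (racemic) | CC(C)(C)C(=O)OC(Oc1cc(OCc2ccccc2)cc(OCc2ccccc2)c1)c1ccc(OCc2ccccc2)c(OCc2ccccc2)c1 | intermediate
17 | (E)-O-[3,5-bis(benzyloxy)phenyl] oxocarbenium ion of 3,4-bis(benzyloxy)benzaldehyde | c1ccccc1COc1cc(OCc2ccccc2)cc(c1)/[O+]=C/c1ccc(OCc2ccccc2)c(OCc2ccccc2)c1 | intermediate (not isolated)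
18 | epicatechin-(4β→8)-epicatechin-(4β→6)-8-bromo-epicatechin dodecabenzyl ether triacetate | c1ccccc1COc1cc(OCc3ccccc3)c2c(c1)O[C@H](c1ccc(OCc3ccccc3)c(OCc3ccccc3)c1)[C@H](OC(C)=O)[C@H]2c1c(OCc3ccccc3)cc(OCc3ccccc3)c2c1O[C@H](c1ccc(OCc3ccccc3)c(OCc3ccccc3)c1)[C@H](OC(C)=O)[C@H]2c1c(OCc3ccccc3)c(Br)c2c(c1OCc3ccccc3)C[C@@H](OC(C)=O)[C@@H](c1ccc(OCc3ccccc3)c(OCc3ccccc3)c1)O2 | intermediate
19 | epicatechin-(4β→8)-epicatechin-(4β→6)-8-bromo-epicatechin dodecabenzyl ether | c1ccccc1COc1cc(OCc3ccccc3)c2c(c1)O[C@H](c1ccc(OCc3ccccc3)c(OCc3ccccc3)c1)[C@H](O)[C@H]2c1c(OCc3ccccc3)cc(OCc3ccccc3)c2c1O[C@H](c1ccc(OCc3ccccc3)c(OCc3ccccc3)c1)[C@H](O)[C@H]2c1c(OCc3ccccc3)c(Br)c2c(c1OCc3ccccc3)C[C@@H](O)[C@@H](c1ccc(OCc3ccccc3)c(OCc3ccccc3)c1)O2 | intermediate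
20 | epicatechin-(4β→8)-epicatechin-(4β→6)-epicatechin (CNP0178679.3) | Oc1cc(O)c2c(c1)O[C@H](c1ccc(O)c(O)c1)[C@H](O)[C@H]2c1c(O)cc(O)c2c1O[C@H](c1ccc(O)c(O)c1)[C@H](O)[C@H]2c1c(O)cc2c(c1O)C[C@@H](O)[C@@H](c1ccc(O)c(O)c1)O2 | target

**Step count and risks**
Total step count: 12. Longest linear sequence: 10 steps (1, 3, 4, 5, 6, 7, 8, 10, 11, 12).

Steps most likely to fail:

1. Step 10 (Proposed new method). The catalyst may pair the wrong faces or give poor endo/exo control, so that the 2,3-trans upper unit forms. The cation may also be captured by an arene C–H instead of the alkene, or the acetal may self-condense. Fallback with known chemistry, setting out from compounds 9 and 5 and returning at compound 18: the iodine of 9 is removed selectively (Pd(PPh3)4, HCO2Na, DMF, 80 °C) to give the deiodinated dimer diacetate F1. Compound 5 is acetylated (Ac2O, pyridine, DMAP) to 3-O-acetyl-4β-(2-ethoxyethoxy)-5,7,3',4'-tetra-O-benzylepicatechin F2. TMSOTf-mediated Friedel–Crafts coupling of F2 with excess F1 (CH2Cl2, −78 °C) should form the 4β→8 interflavan bond directly, trans to the 3-acetoxy group, and give 18.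

2. Step 9. The ambident phenoxide may alkylate on carbon, acyl transfer to the phenoxide may compete, and the labile acetal may hydrolyse during isolation. Fallback, setting out from compounds 13 and 14 and returning at compound 16: NaBH4 reduction of 13 gives 3,4-bis(benzyloxy)benzyl alcohol F3. Mitsunobu etherification of F3 with 14 (PPh3, DIAD, THF) gives 3,5-bis(benzyloxy)phenyl 3,4-bis(benzyloxy)benzyl ether F4. DDQ oxidation of the activated benzylic C–H of F4 in the presence of pivalic acid and 4 Å MS (CH2Cl2, 0 °C) should trap the oxocarbenium ion as pivalate 16.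

3. Step 7. Migratory insertion may be slow at the di-ortho-substituted aryl palladium species, Suzuki-type transmetalation may compete and give the simple vinyl arene, and oxidative addition into the bromide may erode site selectivity. Fallback, setting out from compound 9 and returning at compound 11: Stille coupling of 9 with tributyl(vinyl)stannane (Pd(PPh3)4, toluene, 100 °C) gives the 8-vinyl dimer diacetate F5. Cross-metathesis of F5 with 10 (second-generation Hoveyda–Grubbs catalyst, CH2Cl2, 40 °C) should give the (E)-alkenylboronate 11.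

**Further compounds**
F1 | step 10 | epicatechin-(4β→6)-8-bromo-epicatechin octabenzyl ether diacetate (C8 of the upper unit free) | c1c(OCc3ccccc3)cc(OCc3ccccc3)c2c1O[C@H](c1ccc(OCc3ccccc3)c(OCc3ccccc3)c1)[C@H](OC(C)=O)[C@H]2c1c(OCc3ccccc3)c(Br)c2c(c1OCc3ccccc3)C[C@@H](OC(C)=O)[C@@H](c1ccc(OCc3ccccc3)c(OCc3ccccc3)c1)O2
F2 | step 10 | 3-O-acetyl-4β-(2-ethoxyethoxy)-5,7,3',4'-tetra-O-benzylepicatechin | c1ccccc1COc1cc(OCc3ccccc3)c2c(c1)O[C@H](c1ccc(OCc3ccccc3)c(OCc3ccccc3)c1)[C@H](OC(C)=O)[C@H]2OCCOCC
F3 | step 9 | 3,4-bis(benzyloxy)benzyl alcohol | OCc1ccc(OCc2ccccc2)c(OCc2ccccc2)c1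
F4 | step 9 | 3,5-bis(benzyloxy)phenyl 3,4-bis(benzyloxy)benzyl ether | c1ccccc1COc1cc(OCc2ccccc2)cc(c1)OCc1ccc(OCc2ccccc2)c(OCc2ccccc2)c1
F5 | step 7 | dimer diacetate with a vinyl group on C8 of the middle unit | C=Cc1c(OCc3ccccc3)cc(OCc3ccccc3)c2c1O[C@H](c1ccc(OCc3ccccc3)c(OCc3ccccc3)c1)[C@H](OC(C)=O)[C@H]2c1c(OCc3ccccc3)c(Br)c2c(c1OCc3ccccc3)C[C@@H](OC(C)=O)[C@@H](c1ccc(OCc3ccccc3)c(OCc3ccccc3)c1)O2
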